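**Plan**

- Retrosynthesis cuts, in order: the prenyl C=C (cross-metathesis of an allyl group); the aryl–C(=O) bond (Friedel–Crafts with (R)-2-methylbutanoyl chloride); two bonds of the benzene ring, C(OH)–C(CH2-pyranone) and C(OMe)–C(side chain); the CH2–C(sp) bond; the pyranone ring.
- Enabling feature: the benzene ring carries oxygen on three alternate carbons, and the one methyl ether oxygen sits on the carbon flanked by the two carbon arms. These oxygens map onto a ketene carbonyl O (the free OH), the 3-siloxy O of a cyclobutenone and the O of an alkynyl methyl ether.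
- Forward: the pyranone ring is made first (silyl enol ether + malonyl dichloride) and elaborated to a pyranonylmethyl methoxyalkyne; a 3-siloxycyclobutenone is made from a siloxyalkyne and ketene; the benzene ring is closed last by their thermal benzannulation.
- Endgame: one fluoride treatment frees all three hydroxyls, the acyl group enters at the only vacant ring carbon, and metathesis turns allyl into prenyl.
- Stereochemistry: the single stereocenter is bought as (R)-2-methylbutanoic acid and is introduced late under acidic, non-enolising conditions, followed only by a neutral metathesis.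

Key step: step 11

Assumption: the prenyl chain is carried as an allyl group until the last step, because a prenyl alkene next to a free phenol is not expected to survive the Lewis-acid acylation; ketene is taken as the gas from pyrolysis of acetone, and (R)-2-methylbutanoic acid as the purchased single enantiomer.

**Route**

Step 1
Reactants: 1 pentan-3-one
Product: 2 (Z)-3-(trimethylsilyloxy)pent-2-ene
Conditions: Me3SiCl, Et3N, DMF, 80 °C
Reagents that add atoms: chlorotrimethylsilane, C[Si](C)(C)Cl
Why: Thermodynamic silyl enol ether formation on a symmetrical ketone admits only one regioisomer, and the alkene geometry is of no consequence because it disappears in step 2.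

Step 2
Reactants: 2 (Z)-3-(trimethylsilyloxy)pent-2-ene; 3 malonyl dichloride
Product: 5 6-ethyl-4-hydroxy-5-methyl-2H-pyran-2-one, via diketo acid chloride 4 (not isolated)
Conditions: Et2O, −78 °C → rt
Reagents that add atoms: none
Why: C-acylation of the silyl enol ether by one acid chloride function gives 4, whose ketone enol oxygen closes onto the second acid chloride in a six-membered lactonisation, an established synthesis of 4-hydroxy-2-pyranones from silyl enol ethers.

Step 3
Reactants: 5 6-ethyl-4-hydroxy-5-methyl-2H-pyran-2-one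
Product: 6 6-ethyl-5-methyl-4-[2-(trimethylsilyl)ethoxy]-2H-pyran-2-one
Conditions: Me3SiCH2CH2OH, PPh3, DIAD, THF, 0 °C → rt
Reagents that add atoms: 2-(trimethylsilyl)ethanol, OCC[Si](C)(C)C
Why: Mitsunobu O-alkylation of the acidic vinylogous acid at O-4 masks a hydroxyl that would otherwise add across the ynol ether made in step 8, with a group that later leaves under fluoride without releasing formaldehyde.

Step 4
Reactants: 6 6-ethyl-5-methyl-4-[2-(trimethylsilyl)ethoxy]-2H-pyran-2-one
Product: 7 3-bromo-6-ethyl-5-methyl-4-[2-(trimethylsilyl)ethoxy]-2H-pyran-2-one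
Conditions: NBS, CH2Cl2, 0 °C → rt, dark
Reagents that add atoms: N-bromosuccinimide, O=C1CCC(=O)N1Br
Why: Electrophilic bromination takes place at C3, the only unsubstituted and enol-ether-like ring carbon (C5 is blocked by methyl), and exclusion of light keeps the allylic C–H bonds untouched.

Step 5
Reactants: 7 3-bromo-6-ethyl-5-methyl-4-[2-(trimethylsilyl)ethoxy]-2H-pyran-2-one; 8 (tributylstannyl)methanol
Product: 9 6-ethyl-3-(hydroxymethyl)-5-methyl-4-[2-(trimethylsilyl)ethoxy]-2H-pyran-2-one
Conditions: Pd(PPh3)4 (5 mol%), 1,4-dioxane, 95 °C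
Reagents that add atoms: none
Why: Stille coupling of the vinylic bromide with the hydroxymethyl stannane transfers CH2OH under neutral conditions that leave the lactone and the silylethyl ether intact.

Step 6
Reactants: 9 6-ethyl-3-(hydroxymethyl)-5-methyl-4-[2-(trimethylsilyl)ethoxy]-2H-pyran-2-one
Product: 10 3-(bromomethyl)-6-ethyl-5-methyl-4-[2-(trimethylsilyl)ethoxy]-2H-pyran-2-one
Conditions: CBr4, PPh3, CH2Cl2, 0 °C; used without storage
Reagents that add atoms: carbon tetrabromide, BrC(Br)(Br)Br
Why: The Appel reaction converts the primary allylic alcohol into the bromide under neutral conditions that do not disturb the acid-labile silylethyl group.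

Step 7
Reactants: 11 chloroacetaldehyde dimethyl acetal
Product: 13 tributyl(methoxyethynyl)stannane, via lithium methoxyacetylide 12 (not isolated)
Conditions: LiNEt2 (3.1 equiv), THF, 0 °C; then Bu3SnCl, −78 °C → rt; distillation
Reagents that add atoms: tributyltin chloride, CCCC[Sn](Cl)(CCCC)CCCC
Why: Twofold elimination (HCl, then methanol) and deprotonation by the amide base give 12, which is trapped at carbon by the tin chloride to give a distillable, amine-free alkynylstannane.

Step 8
Reactants: 10 3-(bromomethyl)-6-ethyl-5-methyl-4-[2-(trimethylsilyl)ethoxy]-2H-pyran-2-one; 13 tributyl(methoxyethynyl)stannane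
Product: 14 6-ethyl-3-(3-methoxyprop-2-yn-1-yl)-5-methyl-4-[2-(trimethylsilyl)ethoxy]-2H-pyran-2-one
Conditions: Pd2(dba)3 (2.5 mol%), P(2-furyl)3 (10 mol%), THF, 50 °C; chromatography on Et3N-deactivated silica
Reagents that add atoms: none
Why: Stille coupling of the allylic-type bromide with the alkynylstannane forms the C(sp3)–C(sp) bond without a basic acetylide, which spares the lactone, the acidic 6-ethyl C–H bonds and the doubly activated propargylic CH2 from isomerisation to an allene.

Step 9
Reactants: 15 pent-1-en-4-yne
Product: 18 triisopropyl(pent-4-en-1-yn-1-yloxy)silane, via lithium acetylide 16 (not isolated), via lithium ynolate 17 (not isolated)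
Conditions: n-BuLi, THF, −78 °C; LiOOt-Bu (from t-BuOOH and LiN(SiMe3)2), −78 → 0 °C; i-Pr3SiOTf, −78 °C
Reagents that add atoms: tert-butyl hydroperoxide (as its lithium salt), CC(C)(C)OO; triisopropylsilyl trifluoromethanesulfonate, CC(C)[Si](OS(=O)(=O)C(F)(F)F)(C(C)C)C(C)C
Why: Oxygen transfer from lithium tert-butyl peroxide to acetylide 16 is a known acetylide oxidation to the ynolate 17, and the bulky silyl triflate silylates it on oxygen to give a siloxyalkyne stable enough to purify.

Step 10
Reactants: 18 triisopropyl(pent-4-en-1-yn-1-yloxy)silane; 19 acetone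
Product: 21 2-allyl-3-(triisopropylsilyloxy)cyclobut-2-en-1-one, via ketene 20 (not isolated)
Conditions: ketene gas from pyrolysis of acetone (ketene lamp), passed into 18 in CH2Cl2, 0 °C → rt
Reagents that add atoms: none
Why: The thermal [2+2] cycloaddition of ketene with a siloxyalkyne, in which the alkyne carbon beta to oxygen bonds to the ketene carbonyl carbon, is a known route to 2-alkyl-3-siloxycyclobutenones, and the isolated allyl alkene does not react with ketene.

Step 11
Reactants: 21 2-allyl-3-(triisopropylsilyloxy)cyclobut-2-en-1-one; 14 6-ethyl-3-(3-methoxyprop-2-yn-1-yl)-5-methyl-4-[2-(trimethylsilyl)ethoxy]-2H-pyran-2-one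
Product: 26 3-{[3-allyl-6-hydroxy-2-methoxy-4-(triisopropylsilyloxy)phenyl]methyl}-6-ethyl-5-methyl-4-[2-(trimethylsilyl)ethoxy]-2H-pyran-2-one, via siloxy vinylketene 22 (not isolated), via vinylcyclobutenone 23 (not isolated), via dienylketene 24 (not isolated), via cyclohexadienone 25 (not isolated)
Conditions: 21 (1.15 equiv), toluene, 80 °C then 110 °C, sealed tube, Ar
Reagents that add atoms: none
Why: Heating opens 21 by 4π-electrocyclic ring opening to the siloxy vinylketene 22, which adds across the electron-rich triple bond of 14 in a [2+2] cycloaddition to give 23; a second 4π opening gives dienylketene 24, which closes to cyclohexadienone 25 and enolises to phenol 26. The closest known reaction type is the Danheiser benzannulation of cyclobutenones with alkoxyalkynes, together with the known thermal union of 3-siloxycyclobutenones with oxygenated alkynes to resorcinol derivatives. The benzene ring closes by a thermal, disrotatory 6π-electrocyclisation in which the ketene carbon bonds to the terminal CH2 of the siloxy diene, and aromatisation by tautomerism makes the sequence irreversible. No stereocenter is formed, since the quaternary carbon of 23 is lost on ring opening. The step needs the right orientation in the ketene–alkyne addition: the alkyne carbon beta to the methoxy oxygen, which carries the pyranonylmethyl arm, is the nucleophilic one and bonds to the electrophilic ketene carbonyl carbon, so the methoxy carbon joins the allyl-bearing carbon and ends between the two carbon arms, meta to the new hydroxyl. Chemoselectivity rests on the ynol ether being the only good ketenophile present (the allyl alkene and the pyranone are inert), on the silylethyl group masking the acidic pyranone hydroxyl, and on neutral thermal conditions that leave three differently capped oxygens (OH, OMe, OSi) on the new ring.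

Step 12
Reactants: 26 3-{[3-allyl-6-hydroxy-2-methoxy-4-(triisopropylsilyloxy)phenyl]methyl}-6-ethyl-5-methyl-4-[2-(trimethylsilyl)ethoxy]-2H-pyran-2-one
Product: 27 3-[(3-allyl-4,6-dihydroxy-2-methoxyphenyl)methyl]-6-ethyl-4-hydroxy-5-methyl-2H-pyran-2-one
Conditions: Bu4NF (4 equiv), THF, 0 °C → rt, Ar; 1 M aq. HCl work-up
Reagents that add atoms: none
Why: Fluoride cleaves the aryl silyl ether and triggers beta-elimination of the 2-(trimethylsilyl)ethyl group from the vinylogous ester (as in the cleavage of trimethylsilylethyl esters), so one operation frees all three hydroxyls without setting free formaldehyde that could attack the vacant ring carbon.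

Step 13
Reactants: 28 (R)-2-methylbutanoic acid
Product: 29 (R)-2-methylbutanoyl chloride
Conditions: (COCl)2, DMF (cat.), CH2Cl2, 0 °C → rt; used crude
Reagents that add atoms: oxalyl chloride, O=C(Cl)C(Cl)=O
Why: Acid chloride formation by Vilsmeier-type activation is run without base, so no ketene forms and the alpha stereocenter of 28 is carried over unchanged.

Step 14
Reactants: 27 3-[(3-allyl-4,6-dihydroxy-2-methoxyphenyl)methyl]-6-ethyl-4-hydroxy-5-methyl-2H-pyran-2-one; 29 (R)-2-methylbutanoyl chloride
Product: 30 3-({3-allyl-4,6-dihydroxy-2-methoxy-5-[(2R)-2-methylbutanoyl]phenyl}methyl)-6-ethyl-4-hydroxy-5-methyl-2H-pyran-2-one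
Conditions: 29 (1.2 equiv), TiCl4 (4 equiv), CH2Cl2, −20 → 0 °C; 1 M aq. HCl work-up
Reagents that add atoms: none
Why: Friedel–Crafts acylation can only occur at the single unsubstituted ring carbon, which is activated by two ortho hydroxyls and a para methoxy group, while the terminal allyl alkene should tolerate the cold Lewis acid; the stereocenter comes from 29 and the acidic, non-enolising medium should preserve it.

Step 15
Reactants: 30 3-({3-allyl-4,6-dihydroxy-2-methoxy-5-[(2R)-2-methylbutanoyl]phenyl}methyl)-6-ethyl-4-hydroxy-5-methyl-2H-pyran-2-one; 31 2-methylbut-2-ene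
Product: 32 3-({4,6-dihydroxy-2-methoxy-5-[(2R)-2-methylbutanoyl]-3-(3-methylbut-2-en-1-yl)phenyl}methyl)-6-ethyl-4-hydroxy-5-methyl-2H-pyran-2-one (CNP0279667.1)
Conditions: 31 (large excess), second-generation Grubbs catalyst (H2IMes)(PCy3)Cl2Ru=CHPh (5 mol%), CH2Cl2, 40 °C, sealed
Reagents that add atoms: none
Why: Olefin cross-metathesis of the terminal allyl group with excess 2-methylbut-2-ene gives the trisubstituted prenyl alkene, a standard way to make prenyl arenes that tolerates free phenols, and the neutral conditions leave the stereocenter next to the ketone untouched.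

**Compound list**

1 | pentan-3-one | CCC(=O)CC | starting material
2 | (Z)-3-(trimethylsilyloxy)pent-2-ene | C/C=C(\O[Si](C)(C)C)CC | intermediate
3 | malonyl dichloride | O=C(Cl)CC(=O)Cl | starting material
4 | 4-methyl-3,5-dioxoheptanoyl chloride (racemic, not isolated) | CCC(=O)C(C)C(=O)CC(=O)Cl | intermediate
5 | 6-ethyl-4-hydroxy-5-methyl-2H-pyran-2-one | CCc1oc(=O)cc(O)c1C | intermediate
6 | 6-ethyl-5-methyl-4-[2-(trimethylsilyl)ethoxy]-2H-pyran-2-one | CCc1oc(=O)cc(OCC[Si](C)(C)C)c1C | intermediate
7 | 3-bromo-6-ethyl-5-methyl-4-[2-(trimethylsilyl)ethoxy]-2H-pyran-2-one | CCc1oc(=O)c(Br)c(OCC[Si](C)(C)C)c1C | intermediate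
8 | (tributylstannyl)methanol | OC[Sn](CCCC)(CCCC)CCCC | starting material
9 | 6-ethyl-3-(hydroxymethyl)-5-methyl-4-[2-(trimethylsilyl)ethoxy]-2H-pyran-2-one | CCc1oc(=O)c(CO)c(OCC[Si](C)(C)C)c1C | intermediate
10 | 3-(bromomethyl)-6-ethyl-5-methyl-4-[2-(trimethylsilyl)ethoxy]-2H-pyran-2-one | CCc1oc(=O)c(CBr)c(OCC[Si](C)(C)C)c1C | intermediate
11 | chloroacetaldehyde dimethyl acetal (2-chloro-1,1-dimethoxyethane) | COC(CCl)OC | starting material
12 | lithium methoxyacetylide (not isolated) | [Li]C#COC | intermediate
13 | tributyl(methoxyethynyl)stannane | CCCC[Sn](CCCC)(CCCC)C#COC | intermediate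
14 | 6-ethyl-3-(3-methoxyprop-2-yn-1-yl)-5-methyl-4-[2-(trimethylsilyl)ethoxy]-2H-pyran-2-one | COC#CCc1c(OCC[Si](C)(C)C)c(C)c(CC)oc1=O | intermediate
15 | pent-1-en-4-yne | C#CCC=C | starting material
16 | lithium pent-4-en-1-yn-1-ide (not isolated) | [Li]C#CCC=C | intermediate
17 | lithium pent-4-en-1-yn-1-olate (not isolated) | [Li]OC#CCC=C | intermediate
18 | triisopropyl(pent-4-en-1-yn-1-yloxy)silane | C=CCC#CO[Si](C(C)C)(C(C)C)C(C)C | intermediate
19 | acetone | CC(C)=O | starting material
20 | ketene (ethenone, not isolated) | C=C=O | intermediate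
21 | 2-allyl-3-(triisopropylsilyloxy)cyclobut-2-en-1-one | O=C1CC(O[Si](C(C)C)(C(C)C)C(C)C)=C1CC=C | intermediate
22 | 2-allyl-3-(triisopropylsilyloxy)buta-1,3-dien-1-one (siloxy vinylketene, not isolated) | O=C=C(CC=C)C(=C)O[Si](C(C)C)(C(C)C)C(C)C | intermediate
23 | 4-allyl-2-({6-ethyl-5-methyl-2-oxo-4-[2-(trimethylsilyl)ethoxy]-2H-pyran-3-yl}methyl)-3-methoxy-4-[1-(triisopropylsilyloxy)ethenyl]cyclobut-2-en-1-one (racemic, not isolated) | O=C1C(Cc2c(OCC[Si](C)(C)C)c(C)c(CC)oc2=O)=C(OC)C1(CC=C)C(=C)O[Si](C(C)C)(C(C)C)C(C)C | intermediate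
24 | 4-allyl-2-({6-ethyl-5-methyl-2-oxo-4-[2-(trimethylsilyl)ethoxy]-2H-pyran-3-yl}methyl)-3-methoxy-5-(triisopropylsilyloxy)hexa-1,3,5-trien-1-one, ketene and siloxyvinyl groups cis on the central double bond (not isolated) | O=C=C(Cc1c(OCC[Si](C)(C)C)c(C)c(CC)oc1=O)/C(OC)=C(CC=C)\C(=C)O[Si](C(C)C)(C(C)C)C(C)C | intermediate
25 | 4-allyl-2-({6-ethyl-5-methyl-2-oxo-4-[2-(trimethylsilyl)ethoxy]-2H-pyran-3-yl}methyl)-3-methoxy-5-(triisopropylsilyloxy)cyclohexa-2,4-dien-1-one (not isolated) | O=C1CC(O[Si](C(C)C)(C(C)C)C(C)C)=C(CC=C)C(OC)=C1Cc1c(OCC[Si](C)(C)C)c(C)c(CC)oc1=O | intermediate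
26 | 3-{[3-allyl-6-hydroxy-2-methoxy-4-(triisopropylsilyloxy)phenyl]methyl}-6-ethyl-5-methyl-4-[2-(trimethylsilyl)ethoxy]-2H-pyran-2-one | C=CCc1c(O[Si](C(C)C)(C(C)C)C(C)C)cc(O)c(Cc2c(OCC[Si](C)(C)C)c(C)c(CC)oc2=O)c1OC | intermediate
27 | 3-[(3-allyl-4,6-dihydroxy-2-methoxyphenyl)methyl]-6-ethyl-4-hydroxy-5-methyl-2H-pyran-2-one | C=CCc1c(O)cc(O)c(Cc2c(O)c(C)c(CC)oc2=O)c1OC | intermediate
28 | (R)-2-methylbutanoic acid | OC(=O)[C@H](C)CC | starting material
29 | (R)-2-methylbutanoyl chloride | ClC(=O)[C@H](C)CC | intermediate
30 | 3-({3-allyl-4,6-dihydroxy-2-methoxy-5-[(2R)-2-methylbutanoyl]phenyl}methyl)-6-ethyl-4-hydroxy-5-methyl-2H-pyran-2-one | C=CCc1c(O)c(C(=O)[C@H](C)CC)c(O)c(Cc2c(O)c(C)c(CC)oc2=O)c1OC | intermediate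
31 | 2-methylbut-2-ene | CC=C(C)C | starting material
32 | 3-({4,6-dihydroxy-2-methoxy-5-[(2R)-2-methylbutanoyl]-3-(3-methylbut-2-en-1-yl)phenyl}methyl)-6-ethyl-4-hydroxy-5-methyl-2H-pyran-2-one | CCc1oc(=O)c(Cc2c(O)c(C(=O)[C@H](C)CC)c(O)c(CC=C(C)C)c2OC)c(O)c1C | target

**Step count**

Total: 15 steps. Longest linear sequence: 11 steps (1, 2, 3, 4, 5, 6, 8, 11, 12, 14, 15).

**Steps most likely to fail**

1. Step 11 (benzannulation). The siloxy vinylketene may be consumed by dimerisation, or by acylating the phenol already formed, faster than the hindered ynol ether captures it. The ynol ether may also isomerise or hydrate on prolonged heating, and a reversed orientation in the ketene–alkyne addition would misplace the methoxy group.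
 Fallback (sets out from 29 and 5, comes back at 32): the benzene ring is bought instead of built. Phloroglucinol is C-acylated with 29 (AlCl3, PhNO2/CH2Cl2) to give (2R)-2-methyl-1-(2,4,6-trihydroxyphenyl)butan-1-one F1. The non-chelated para hydroxyl is methylated (Me2SO4, K2CO3, acetone) to give (2R)-1-(2,6-dihydroxy-4-methoxyphenyl)-2-methylbutan-1-one F2. C-prenylation with prenyl bromide (DBU, THF, 0 °C) then gives (2R)-1-[2,6-dihydroxy-4-methoxy-3-(3-methylbut-2-en-1-yl)phenyl]-2-methylbutan-1-one F3. Separately, pyranone 5 is converted with Eschenmoser's salt (dimethylmethylideneammonium iodide) into the Mannich base 3-[(dimethylamino)methyl]-6-ethyl-4-hydroxy-5-methyl-2H-pyran-2-one F4. Warming F4 with F3 should alkylate the one remaining ring carbon, with loss of dimethylamine, and give 32 directly.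

2. Step 14 (acylation). Ipso-protonation of the very electron-rich ring may split off the pyranonylmethyl arm (scission of the methylene bridge). The three hydroxyls may be O-acylated without migration to carbon, and the alpha stereocenter may erode through enolisation in the Lewis-acidic medium.
 Fallback (sets out from 26 and 28, comes back at 30): the acyl group is first placed on oxygen and then shifted to carbon. Steglich esterification of the single free phenol of 26 with acid 28 (DCC, DMAP cat., CH2Cl2, 0 °C) gives 4-allyl-2-({6-ethyl-5-methyl-2-oxo-4-[2-(trimethylsilyl)ethoxy]-2H-pyran-3-yl}methyl)-3-methoxy-5-(triisopropylsilyloxy)phenyl (2R)-2-methylbutanoate F5. A Fries rearrangement with TiCl4 (CH2Cl2, −40 → 0 °C) should move the acyl group to the only free ortho carbon and is expected to strip the trimethylsilylethyl group at the same time, giving 3-({3-allyl-6-hydroxy-2-methoxy-5-[(2R)-2-methylbutanoyl]-4-(triisopropylsilyloxy)phenyl}methyl)-6-ethyl-4-hydroxy-5-methyl-2H-pyran-2-one F6. Bu4NF buffered with AcOH then removes the triisopropylsilyl group to give 30.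

3. Step 8 (alkynyl Stille coupling). Transmetalation from tin may be slow, the ynol ether may decompose in the presence of zerovalent palladium, and the product may undergo propargyl-to-allenyl isomerisation or hydration on silica.
 Fallback (sets out from 10 and 12, comes back at 14): the same C(sp3)–C(sp) bond is formed without palladium or tin by SN2 displacement. Lithium methoxyacetylide 12, generated as in step 7 but not stannylated, is added to bromide 10 in THF/DMPU at −78 °C. This fallback makes no compound outside the list (F0).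

**Further compounds**

F1 | step 11 | (2R)-2-methyl-1-(2,4,6-trihydroxyphenyl)butan-1-one | O=C(c1c(O)cc(O)cc1O)[C@H](C)CC
F2 | step 11 | (2R)-1-(2,6-dihydroxy-4-methoxyphenyl)-2-methylbutan-1-one | O=C(c1c(O)cc(OC)cc1O)[C@H](C)CC
F3 | step 11 | (2R)-1-[2,6-dihydroxy-4-methoxy-3-(3-methylbut-2-en-1-yl)phenyl]-2-methylbutan-1-one | O=C(c1c(O)cc(OC)c(CC=C(C)C)c1O)[C@H](C)CC
F4 | step 11 | 3-[(dimethylamino)methyl]-6-ethyl-4-hydroxy-5-methyl-2H-pyran-2-one | CCc1oc(=O)c(CN(C)C)c(O)c1C
F5 | step 14 | 4-allyl-2-({6-ethyl-5-methyl-2-oxo-4-[2-(trimethylsilyl)ethoxy]-2H-pyran-3-yl}methyl)-3-methoxy-5-(triisopropylsilyloxy)phenyl (2R)-2-methylbutanoate | C=CCc1c(O[Si](C(C)C)(C(C)C)C(C)C)cc(OC(=O)[C@H](C)CC)c(Cc2c(OCC[Si](C)(C)C)c(C)c(CC)oc2=O)c1OC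
F6 | step 14 | 3-({3-allyl-6-hydroxy-2-methoxy-5-[(2R)-2-methylbutanoyl]-4-(triisopropylsilyloxy)phenyl}methyl)-6-ethyl-4-hydroxy-5-methyl-2H-pyran-2-one | C=CCc1c(O[Si](C(C)C)(C(C)C)C(C)C)c(C(=O)[C@H](C)CC)c(O)c(Cc2c(O)c(C)c(CC)oc2=O)c1OC
F0 | step 8 | none | none
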